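**Plan**

Retrosynthetic cuts, in order: the hydroxytyrosyl ester C–O bond; the C3 formyl group back to a vinyl group; the C5–CO2Me bond back to a C5=C6 enol ether; O1 out of the ring (retro-Baeyer–Villiger); the C2–CH3 and C3–vinyl bonds together; last the C4–CH2 bond of the acetate arm.
Enabling feature: without O1, the dihydropyran O1–C2–C3–C4–C5–C6 becomes the carbocycle C6–C2–C3–C4–C5. This is a cyclopentanone (C6 = carbonyl) whose C2 methyl, C3 one-carbon branch and C4 acetate arm alternate faces. Addition to a 4-substituted cyclopent-2-enone followed by alkylation of the resulting enolate gives exactly this trans,trans pattern.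
Forward order: the five-membered ring is bought. The arm is attached at C4, and vinyl and methyl are added in one flask. Oxygen insertion between C6 and C2 expands the carbocycle to the six-membered lactone, the only ring-forming event. The lactone is reduced, dehydrated and acylated at C5; ester exchange, alkene cleavage and debenzylation finish the route.
Stereochemistry: C4 comes from enantiopure (1R,4S)-cis-4-acetoxycyclopent-2-en-1-ol by palladium-catalysed substitution with net retention. C3 is set anti to C4 and C2 anti to C3 in the key step, and C2 migrates to oxygen with retention.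

Key step: step 4

Remark: pyran numbering (O1, C2, C3, C4, C5, C6) is used for the ring atoms of every intermediate from 6 on, C6 being the carbonyl carbon of the carbocycles. Compounds 4 (malonate carbon), 12 and 13 (C6) and 21 (carbinol carbon) are taken as epimer mixtures at centres that the following operation removes.

Step 1
Reactants: 1 (1R,4S)-cis-4-acetoxycyclopent-2-en-1-ol; 2 tert-butyl methyl malonate
Product: 4 tert-butyl methyl 2-[(1S,4R)-4-hydroxycyclopent-2-en-1-yl]malonate, via sodium malonate enolate 3 (not isolated)
Conditions: 2, NaH, THF, 0 °C; then 1, Pd(PPh3)4 (3 mol %), THF, rt → 50 °C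
Reagents that add atoms: none
Why: Tsuji–Trost allylic alkylation: zerovalent palladium ionises the allylic acetate from the face opposite the leaving group and the soft malonate anion 3 attacks the π-allyl terminus remote from the free hydroxyl, again opposite the metal, so that two inversions place the new C4–C bond on the face the acetate occupied (cis to OH) and thereby set C4, the malonate carbon being an irrelevant epimer mixture.

Step 2
Reactants: 4 tert-butyl methyl 2-[(1S,4R)-4-hydroxycyclopent-2-en-1-yl]malonate
Product: 5 tert-butyl 2-[(1R,4R)-4-hydroxycyclopent-2-en-1-yl]acetate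
Conditions: LiCl, H2O, DMSO, 130 °C
Reagents that add atoms: none
Why: Krapcho dealkoxycarbonylation: chloride removes the unhindered methyl group by SN2 attack, the resulting carboxylate loses CO2 and water protonates the ester enolate, whereas the tert-butyl ester offers no site for SN2 dealkylation and the ring stereocentres are not involved.

Step 3
Reactants: 5 tert-butyl 2-[(1R,4R)-4-hydroxycyclopent-2-en-1-yl]acetate
Product: 6 tert-butyl 2-[(1R)-4-oxocyclopent-2-en-1-yl]acetate
Conditions: MnO2 (activated, excess), CH2Cl2, rt
Reagents that add atoms: none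
Why: Oxidation of a secondary allylic alcohol with activated MnO2 is selective, neutral and heterogeneous, so the carbinol centre is cleared to the enone while the γ-stereocentre C4 should neither epimerise nor lose its hydrogen to double-bond migration.

Step 4
Reactants: 6 tert-butyl 2-[(1R)-4-oxocyclopent-2-en-1-yl]acetate; 7 vinylmagnesium bromide; 8 iodomethane
Product: 10 tert-butyl 2-[(1R,2R,3S)-3-methyl-4-oxo-2-vinylcyclopentyl]acetate, via bromomagnesium enolate 9 (not isolated)
Conditions: CuBr·SMe2 (15 mol %), 7 (1.3 equiv, slow addition), THF–Me2S, −78 → −40 °C; then 8 (5 equiv), DMPU, −40 → 0 °C; aq NH4Cl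
Reagents that add atoms: vinylmagnesium bromide (7), C=C[Mg]Br; iodomethane (8), CI
Why: Transmetalation of 7 to monovalent copper gives a vinylcuprate that binds the C2=C3 π bond of 6, adds oxidatively at C3 to a trivalent copper β-adduct and reductively eliminates, which makes the C3–vinyl bond, returns copper to the cycle and leaves enolate 9, whose aggregate DMPU loosens so that C2 displaces iodide from 8 and makes the C2–CH3 bond. The closest known reaction type is the three-component coupling of cyclopentenones, that is copper-mediated conjugate addition followed by alkylation of the regiodefined enolate, the standard entry to 2,3-trans-disubstituted cyclopentanones. No ring is closed; two C–C bonds and two stereocentres are created on the existing five-membered ring. C3 is controlled by the C4 side chain, which shields its own face of the flat enone so that vinyl is delivered anti to it, and C2 is controlled by the new vinyl group, iodomethane approaching the enolate from the opposite face, while any cis epimer can be drained to the more stable trans ketone by mild base because C2 is α to the carbonyl. The step needs 1,4- over 1,2-addition (secured by copper catalysis at low temperature and a low stationary concentration of 7), C2- over C5- and mono- over polymethylation (secured by the regiodefined enolate, the excess of the very reactive iodomethane and a temperature at or below 0 °C that keeps proton exchange between 9 and 10 slow), and survival of the ester (secured by the bulk of the tert-butyl group).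

Step 5
Reactants: 10 tert-butyl 2-[(1R,2R,3S)-3-methyl-4-oxo-2-vinylcyclopentyl]acetate
Product: 11 tert-butyl 2-[(2S,3R,4R)-2-methyl-6-oxo-3-vinyltetrahydro-2H-pyran-4-yl]acetate
Conditions: Me3SiOOSiMe3 (1.5 equiv), Me3SiOTf (10 mol %), CH2Cl2, −40 → −20 °C
Reagents that add atoms: bis(trimethylsilyl) peroxide, C[Si](C)(C)OO[Si](C)(C)C
Why: Baeyer–Villiger oxidation with a silyl peroxide under silyl triflate catalysis: the peroxide adds to the activated C6 carbonyl and the secondary C2 migrates to oxygen with retention of configuration in preference to the C5 methylene, while this oxidant, which does not epoxidise isolated alkenes, should leave the vinyl group untouched.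

Step 6
Reactants: 11 tert-butyl 2-[(2S,3R,4R)-2-methyl-6-oxo-3-vinyltetrahydro-2H-pyran-4-yl]acetate
Product: 12 tert-butyl 2-[(2S,3R,4R)-6-hydroxy-2-methyl-3-vinyltetrahydro-2H-pyran-4-yl]acetate (anomer mixture)
Conditions: i-Bu2AlH (1.1 equiv), toluene, −78 °C; aq potassium sodium tartrate
Reagents that add atoms: none
Why: Partial reduction of a lactone with one equivalent of i-Bu2AlH at −78 °C stops at the stable aluminium hemiacetal, the hindered tert-butyl ester being reduced far more slowly, and the new C6 centre is an anomer mixture that step 7 erases.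

Step 7
Reactants: 12 tert-butyl 2-[(2S,3R,4R)-6-hydroxy-2-methyl-3-vinyltetrahydro-2H-pyran-4-yl]acetate
Product: 14 tert-butyl 2-[(2S,3R,4S)-2-methyl-3-vinyl-3,4-dihydro-2H-pyran-4-yl]acetate, via anomeric mesylate 13 (not isolated)
Conditions: MsCl, Et3N (excess), CH2Cl2, −40 °C → reflux
Reagents that add atoms: none
Why: Sulfonylation–elimination of a lactol, the reaction type used to make glycal-like enol ethers from 2-deoxy hemiacetals: mesylate 13 ionises easily next to O1 and triethylamine removes a C5 proton, the only β-hydrogens available, to give the C5=C6 enol ether without touching C2, C3 or C4 (the C4 descriptor changes only because priorities change).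

Step 8
Reactants: 14 tert-butyl 2-[(2S,3R,4S)-2-methyl-3-vinyl-3,4-dihydro-2H-pyran-4-yl]acetate
Product: 15 tert-butyl 2-[(2S,3R,4R)-2-methyl-5-(trichloroacetyl)-3-vinyl-3,4-dihydro-2H-pyran-4-yl]acetate
Conditions: Cl3CCOCl, pyridine, CH2Cl2, 0 °C → rt
Reagents that add atoms: trichloroacetyl chloride, ClC(Cl)(Cl)C(=O)Cl
Why: Electrophilic C-acylation of an enol ether: the nucleophilic β-carbon C5 attacks the highly electrophilic acid chloride and pyridine removes HCl to restore the C5=C6 bond, a standard way to functionalise dihydropyrans of the iridoid type, in which the unactivated vinyl group cannot compete.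

Step 9
Reactants: 15 tert-butyl 2-[(2S,3R,4R)-2-methyl-5-(trichloroacetyl)-3-vinyl-3,4-dihydro-2H-pyran-4-yl]acetate
Product: 16 methyl (2S,3R,4R)-4-(2-tert-butoxy-2-oxoethyl)-2-methyl-3-vinyl-3,4-dihydro-2H-pyran-5-carboxylate
Conditions: NaOMe (cat.), MeOH, 0 °C → rt
Reagents that add atoms: methanol, CO
Why: Haloform-type cleavage: methoxide adds to the trichloromethyl ketone and expels the trichloromethyl anion, which methanol protonates to chloroform with regeneration of methoxide, while the tert-butyl ester resists transesterification and no stereocentre is acidic enough to be affected.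

Step 10
Reactants: 16 methyl (2S,3R,4R)-4-(2-tert-butoxy-2-oxoethyl)-2-methyl-3-vinyl-3,4-dihydro-2H-pyran-5-carboxylate
Product: 17 2-[(2S,3R,4R)-5-(methoxycarbonyl)-2-methyl-3-vinyl-3,4-dihydro-2H-pyran-4-yl]acetic acid
Conditions: CF3CO2H–CH2Cl2, 0 °C → rt
Reagents that add atoms: none
Why: Acidolysis of a tert-butyl ester by alkyl–oxygen fission to the tert-butyl cation, lost as isobutene, is selective because the methyl ester cannot fragment in this way and the ester-conjugated enol ether (a vinylogous carbonate) and the monosubstituted alkene are too weakly basic to react in anhydrous acid.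

Step 11
Reactants: 18 hydroxytyrosol
Product: 19 2-[3,4-bis(benzyloxy)phenyl]ethanol
Conditions: BnBr (2.2 equiv), K2CO3, acetone, reflux, Ar
Reagents that add atoms: benzyl bromide, BrCc1ccccc1
Why: Williamson ether synthesis: K2CO3 deprotonates only the two phenols, so both are benzylated while the much less acidic primary alcohol stays free, and exclusion of air prevents oxidation of the catecholate.

Step 12
Reactants: 17 2-[(2S,3R,4R)-5-(methoxycarbonyl)-2-methyl-3-vinyl-3,4-dihydro-2H-pyran-4-yl]acetic acid; 19 2-[3,4-bis(benzyloxy)phenyl]ethanol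
Product: 20 methyl (2S,3R,4R)-4-{2-[2-(3,4-bis(benzyloxy)phenyl)ethoxy]-2-oxoethyl}-2-methyl-3-vinyl-3,4-dihydro-2H-pyran-5-carboxylate
Conditions: DCC, DMAP (cat.), CH2Cl2, 0 °C → rt
Reagents that add atoms: none
Why: Steglich esterification of an unhindered acetic acid side chain with a primary alcohol proceeds under neutral conditions through DMAP-mediated acyl transfer, and the acid carries no α-stereocentre that could be lost.

Step 13
Reactants: 20 methyl (2S,3R,4R)-4-{2-[2-(3,4-bis(benzyloxy)phenyl)ethoxy]-2-oxoethyl}-2-methyl-3-vinyl-3,4-dihydro-2H-pyran-5-carboxylate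
Product: 22 methyl (2S,3R,4R)-4-{2-[2-(3,4-bis(benzyloxy)phenyl)ethoxy]-2-oxoethyl}-3-formyl-2-methyl-3,4-dihydro-2H-pyran-5-carboxylate, via vicinal diol 21 (not isolated)
Conditions: OsO4 (2 mol %), NaIO4 (3 equiv), 2,6-lutidine, dioxane–H2O, 0 °C → rt
Reagents that add atoms: osmium tetroxide, O=[Os](=O)(=O)=O; sodium periodate, [Na+].[O-]I(=O)(=O)=O
Why: Lemieux–Johnson oxidation: OsO4 should dihydroxylate the exposed monosubstituted vinyl group faster than the trisubstituted C5=C6 bond, which is deactivated by ester conjugation and flanked by C4, periodate then cleaves diol 21 and reoxidises osmium, the benzyl ethers shield the catechol from periodate, and the lutidine buffer keeps C3, whose configuration is simply retained, from enolising.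

Step 14
Reactants: 22 methyl (2S,3R,4R)-4-{2-[2-(3,4-bis(benzyloxy)phenyl)ethoxy]-2-oxoethyl}-3-formyl-2-methyl-3,4-dihydro-2H-pyran-5-carboxylate
Product: 23 methyl (2S,3R,4R)-4-{2-[2-(3,4-dihydroxyphenyl)ethoxy]-2-oxoethyl}-3-formyl-2-methyl-3,4-dihydro-2H-pyran-5-carboxylate (CNP0172886.1)
Conditions: H2 (1 atm), Pd/C, EtOAc, rt
Reagents that add atoms: none
Why: Hydrogenolysis of aryl benzyl ethers over palladium on carbon is neutral, which avoids enolisation at C3 and β-elimination of O1 from the β-alkoxy aldehyde, while the ester-conjugated trisubstituted enol ether, the aliphatic aldehyde and the 2-arylethyl ester are attacked much more slowly than the benzylic C–O bonds.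

**Compound list**

1 | (1R,4S)-cis-4-acetoxycyclopent-2-en-1-ol | O[C@H]1C=C[C@@H](OC(C)=O)C1 | starting material
2 | tert-butyl methyl malonate | COC(=O)CC(=O)OC(C)(C)C | starting material
3 | sodium enolate of tert-butyl methyl malonate | [Na+].COC(=O)[CH-]C(=O)OC(C)(C)C | intermediate
4 | tert-butyl methyl 2-[(1S,4R)-4-hydroxycyclopent-2-en-1-yl]malonate (epimers at the malonate carbon) | O[C@H]1C=C[C@@H](C(C(=O)OC)C(=O)OC(C)(C)C)C1 | intermediate
5 | tert-butyl 2-[(1R,4R)-4-hydroxycyclopent-2-en-1-yl]acetate | O[C@H]1C=C[C@@H](CC(=O)OC(C)(C)C)C1 | intermediate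
6 | tert-butyl 2-[(1R)-4-oxocyclopent-2-en-1-yl]acetate | O=C1C=C[C@@H](CC(=O)OC(C)(C)C)C1 | intermediate
7 | vinylmagnesium bromide | C=C[Mg]Br | starting material
8 | iodomethane | CI | starting material
9 | bromomagnesium (3R,4R)-4-(2-tert-butoxy-2-oxoethyl)-3-vinylcyclopent-1-en-1-olate | Br[Mg]OC1=C[C@H](C=C)[C@@H](CC(=O)OC(C)(C)C)C1 | intermediate
10 | tert-butyl 2-[(1R,2R,3S)-3-methyl-4-oxo-2-vinylcyclopentyl]acetate (all-trans) | O=C1[C@@H](C)[C@H](C=C)[C@@H](CC(=O)OC(C)(C)C)C1 | intermediate
11 | tert-butyl 2-[(2S,3R,4R)-2-methyl-6-oxo-3-vinyltetrahydro-2H-pyran-4-yl]acetate | O=C1O[C@@H](C)[C@H](C=C)[C@@H](CC(=O)OC(C)(C)C)C1 | intermediate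
12 | tert-butyl 2-[(2S,3R,4R)-6-hydroxy-2-methyl-3-vinyltetrahydro-2H-pyran-4-yl]acetate (anomers) | OC1O[C@@H](C)[C@H](C=C)[C@@H](CC(=O)OC(C)(C)C)C1 | intermediate
13 | tert-butyl 2-[(2S,3R,4R)-2-methyl-6-(methylsulfonyloxy)-3-vinyltetrahydro-2H-pyran-4-yl]acetate (anomers) | CS(=O)(=O)OC1O[C@@H](C)[C@H](C=C)[C@@H](CC(=O)OC(C)(C)C)C1 | intermediate
14 | tert-butyl 2-[(2S,3R,4S)-2-methyl-3-vinyl-3,4-dihydro-2H-pyran-4-yl]acetate | C1=CO[C@@H](C)[C@H](C=C)[C@H]1CC(=O)OC(C)(C)C | intermediate
15 | tert-butyl 2-[(2S,3R,4R)-2-methyl-5-(trichloroacetyl)-3-vinyl-3,4-dihydro-2H-pyran-4-yl]acetate | ClC(Cl)(Cl)C(=O)C1=CO[C@@H](C)[C@H](C=C)[C@H]1CC(=O)OC(C)(C)C | intermediate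
16 | methyl (2S,3R,4R)-4-(2-tert-butoxy-2-oxoethyl)-2-methyl-3-vinyl-3,4-dihydro-2H-pyran-5-carboxylate | COC(=O)C1=CO[C@@H](C)[C@H](C=C)[C@H]1CC(=O)OC(C)(C)C | intermediate
17 | 2-[(2S,3R,4R)-5-(methoxycarbonyl)-2-methyl-3-vinyl-3,4-dihydro-2H-pyran-4-yl]acetic acid | COC(=O)C1=CO[C@@H](C)[C@H](C=C)[C@H]1CC(=O)O | intermediate
18 | hydroxytyrosol, 4-(2-hydroxyethyl)benzene-1,2-diol | OCCc1ccc(O)c(O)c1 | starting material
19 | 2-[3,4-bis(benzyloxy)phenyl]ethanol | OCCc1ccc(OCc2ccccc2)c(OCc2ccccc2)c1 | intermediate
20 | methyl (2S,3R,4R)-4-{2-[2-(3,4-bis(benzyloxy)phenyl)ethoxy]-2-oxoethyl}-2-methyl-3-vinyl-3,4-dihydro-2H-pyran-5-carboxylate | COC(=O)C1=CO[C@@H](C)[C@H](C=C)[C@H]1CC(=O)OCCc1ccc(OCc2ccccc2)c(OCc2ccccc2)c1 | intermediate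
21 | 1,2-diol from dihydroxylation of the vinyl group of 20 (C3 bears CH(OH)CH2OH, carbinol epimers) | COC(=O)C1=CO[C@@H](C)[C@H](C(O)CO)[C@H]1CC(=O)OCCc1ccc(OCc2ccccc2)c(OCc2ccccc2)c1 | intermediate
22 | methyl (2S,3R,4R)-4-{2-[2-(3,4-bis(benzyloxy)phenyl)ethoxy]-2-oxoethyl}-3-formyl-2-methyl-3,4-dihydro-2H-pyran-5-carboxylate | COC(=O)C1=CO[C@@H](C)[C@H](C=O)[C@H]1CC(=O)OCCc1ccc(OCc2ccccc2)c(OCc2ccccc2)c1 | intermediate
23 | methyl (2S,3R,4R)-4-{2-[2-(3,4-dihydroxyphenyl)ethoxy]-2-oxoethyl}-3-formyl-2-methyl-3,4-dihydro-2H-pyran-5-carboxylate | COC(=O)C1=CO[C@@H](C)[C@H](C=O)[C@H]1CC(=O)OCCc1ccc(O)c(O)c1 | target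

**Step count**

Total steps: 14. Longest linear sequence: 13 steps (steps 1–10 and 12–14, from 1 to 23). Step 11 is a one-step side branch.

**Steps most likely to fail**

Step 4. A magnesium enolate alkylates slowly. Proton exchange between 9 and the product may therefore set in and lead to methylation at C5 or to double methylation, and uncatalysed 1,2-addition of 7 may erode the conjugate addition.

- The fallback keeps the disconnection but separates the two bond formations.
- From 6, the copper-catalysed addition of 7 is run in the presence of Me3SiCl (THF, −78 °C). This accelerates the 1,4-pathway and captures the enolate as the isolable trimethylsilyl enol ether F1.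
- Anhydrous benzyltrimethylammonium fluoride and iodomethane 8 in THF then release a metal-free ammonium enolate from F1. It should be methylated regiospecifically at C2, anti to the vinyl group.
- This returns to the route at 10.

Step 5. Oxygen insertion into the flanked cyclopentanone may be too slow at the temperatures at which the silyl triflate spares the tert-butyl ester, so incomplete conversion or ester cleavage could compete. A simple change to a peracid would bring in competing epoxidation of the vinyl group.

- The fallback gives up chemoselectivity on purpose and restores the alkene afterwards.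
- From 10, excess m-chloroperbenzoic acid (NaHCO3, CH2Cl2, rt) should effect both the Baeyer–Villiger insertion and the epoxidation. The product is the epoxy lactone F2, an epimer mixture at the oxirane carbon.
- Reductive deoxygenation follows with Cp2TiCl (trivalent titanium, generated from Cp2TiCl2 and zinc dust, THF, rt). The reagent opens the oxirane to a β-titanoxy radical, captures it and eliminates the titanium–oxygen unit.
- This should regenerate the vinyl group and rejoin the route at 11.

Step 13. Osmylation may not distinguish cleanly between the vinyl group and the C5=C6 bond. The β-alkoxy aldehyde may also suffer enolisation at C3 or β-elimination of O1 on prolonged exposure to the buffered medium.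

- The fallback replaces osmylation by a peracid-based sequence.
- From 20, m-chloroperbenzoic acid (NaHCO3, CH2Cl2, rt), which discriminates more sharply against ester-conjugated alkenes, should give the terminal epoxide F3 as an epimer mixture.
- Periodic acid, H5IO6, in aqueous THF at 0 °C then hydrolyses and cleaves the oxirane in one operation. The acidic pH suppresses enolate chemistry at C3.
- The sequence comes back to the route at 22.

**Further compounds**

F1 | step 4 | tert-butyl 2-[(1R,2R)-4-(trimethylsilyloxy)-2-vinylcyclopent-3-en-1-yl]acetate | C[Si](C)(C)OC1=C[C@H](C=C)[C@@H](CC(=O)OC(C)(C)C)C1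
F2 | step 5 | tert-butyl 2-[(2S,3R,4R)-2-methyl-3-(oxiran-2-yl)-6-oxotetrahydro-2H-pyran-4-yl]acetate (oxirane epimers) | O=C1O[C@@H](C)[C@H](C2CO2)[C@@H](CC(=O)OC(C)(C)C)C1
F3 | step 13 | methyl (2S,3R,4R)-4-{2-[2-(3,4-bis(benzyloxy)phenyl)ethoxy]-2-oxoethyl}-2-methyl-3-(oxiran-2-yl)-3,4-dihydro-2H-pyran-5-carboxylate (oxirane epimers) | COC(=O)C1=CO[C@@H](C)[C@H](C2CO2)[C@H]1CC(=O)OCCc1ccc(OCc2ccccc2)c(OCc2ccccc2)c1
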